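The six-membered ring (7-oxabicyclo[4.1.0]hept-4-ene numbering) is cut at two opposite bonds, the C4=C5 alkene and the bond from the carbinol carbon C2 to the quaternary carbon C1, which gives two three-carbon pieces. The C1–C6 epoxide is carried as a C1=C6 alkene, so the ring is first made as a cyclohexa-1,3-diene. In one flask a (Z)-dienylmagnesium reagent adds to an α-alkoxy aldehyde under chelation control and the resulting triene is closed by ring-closing metathesis. The step exploits the C4=C5 alkene flanked by two allylic ring carbons and the allylic C2 hydroxyl, which later directs epoxidation of C1=C6 to its own face.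

Key step: step 6

Remark on the chemistry: (2R)-but-3-ene-1,2-diol is assumed to be a commercial, enantiopure starting material. The key step is a one-flask sequence of two mechanistically independent reactions (addition, then metathesis), not a single-reagent cascade.

Step 1
Reactants: 1 ethyl (triphenylphosphoranylidene)acetate; 2 N-iodosuccinimide; 3 acrolein
Product: 5 ethyl (2Z)-2-iodopenta-2,4-dienoate, via iodo ylide 4 (not isolated)
Conditions: NIS, CH2Cl2, −20 °C; then acrolein, −20 °C → rt
Reagents that add atoms: N-iodosuccinimide, O=C1CCC(=O)N1I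
Why: One-pot ylide iodination/Wittig olefination; the ester-stabilised iodo ylide 4 should place the ester trans to the vinyl group, so iodine and vinyl end up cis (Z).

Step 2
Reactants: 5 ethyl (2Z)-2-iodopenta-2,4-dienoate
Product: 6 (2Z)-2-iodopenta-2,4-dien-1-ol
Conditions: DIBAL-H (2.2 equiv), CH2Cl2, −78 °C; Rochelle salt
Reagents that add atoms: none
Why: DIBAL-H reduction of the conjugated ester to the allylic alcohol at low temperature should leave the alkenyl iodide and the alkene geometry untouched.

Step 3
Reactants: 7 (2R)-but-3-ene-1,2-diol; 8 4-methoxybenzaldehyde dimethyl acetal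
Product: 9 (4R)-4-ethenyl-2-(4-methoxyphenyl)-1,3-dioxolane
Conditions: PPTS (cat.), CH2Cl2, rt
Reagents that add atoms: 4-methoxybenzaldehyde dimethyl acetal, COC(OC)c1ccc(OC)cc1
Why: Acid-catalysed transacetalisation gives the p-methoxybenzylidene acetal without touching the stereocentre; the acetal carbon is a mixture that disappears in step 4.

Step 4
Reactants: 9 (4R)-4-ethenyl-2-(4-methoxyphenyl)-1,3-dioxolane
Product: 10 (2R)-2-[(4-methoxybenzyl)oxy]but-3-en-1-ol
Conditions: DIBAL-H, CH2Cl2, −78 → 0 °C
Reagents that add atoms: none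
Why: Regioselective reductive acetal opening; aluminium binds the less hindered primary oxygen, so the PMB group should end up on the secondary oxygen.

Step 5
Reactants: 10 (2R)-2-[(4-methoxybenzyl)oxy]but-3-en-1-ol
Product: 11 (2R)-2-[(4-methoxybenzyl)oxy]but-3-enal
Conditions: Dess–Martin periodinane, CH2Cl2, 0 °C; crude aldehyde used at once
Reagents that add atoms: none
Why: Dess–Martin oxidation under non-basic conditions should give the α-alkoxy aldehyde without enolisation of the allylic α-stereocentre.

Step 6
Reactants: 6 (2Z)-2-iodopenta-2,4-dien-1-ol; 11 (2R)-2-[(4-methoxybenzyl)oxy]but-3-enal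
Product: 14 (1R,6R)-2-(hydroxymethyl)-6-[(4-methoxybenzyl)oxy]cyclohexa-2,4-dien-1-ol, via alkenylmagnesium alkoxide 12 (not isolated), via triene diol 13 (not isolated)
Conditions: 6, i-PrMgCl·LiCl (2.1 equiv), THF, −20 °C; MgBr2·OEt2, CH2Cl2, then 11, −78 °C; AcOH; then Grubbs II (5 mol %), CH2Cl2, 40 °C, same flask
Reagents that add atoms: none
Why: Deprotonation and iodine–magnesium exchange convert 6 into the dimagnesium species 12 with retention of the Z geometry, and 12 adds to aldehyde 11 held in a five-membered magnesium chelate between the carbonyl oxygen and the PMB ether oxygen, on the face opposite the α-vinyl group (Cram chelate model); this forms the bond between the carbinol carbon and the future quaternary ring carbon and sets the new carbinol centre (5R in 13, syn to the ether oxygen). After protonation the ruthenium alkylidene engages the two terminal vinyl groups of triene 13 and closes the six-membered ring by ring-closing metathesis with loss of ethene, which creates the ring alkene, necessarily cis. The closest known reaction types are the chelation-controlled Grignard addition to α-alkoxy aldehydes and the diene–ene ring-closing metathesis that gives cyclohexa-1,3-dienes. The step needs three selectivities: syn addition, secured by the chelating PMB ether and the weakly coordinating CH2Cl2 medium; retention of the Z alkene, secured by the configurational stability of alkenylmagnesium reagents, which puts the carbinol carbon and the vinyl group cis so that only a six-membered ring can close; and reaction of the catalyst at the terminal alkenes only, secured by the inert trisubstituted alkene. No stereocentre is created in the metathesis stage.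

Step 7
Reactants: 14 (1R,6R)-2-(hydroxymethyl)-6-[(4-methoxybenzyl)oxy]cyclohexa-2,4-dien-1-ol; 15 tert-butyl hydroperoxide
Product: 16 (1S,2S,3R,6R)-1-(hydroxymethyl)-3-[(4-methoxybenzyl)oxy]-7-oxabicyclo[4.1.0]hept-4-en-2-ol
Conditions: VO(acac)2 (cat.), TBHP, CH2Cl2, 0 °C → rt
Reagents that add atoms: tert-butyl hydroperoxide, CC(C)(C)OO
Why: Hydroxyl-directed vanadium-catalysed epoxidation; the ring hydroxyl binds vanadium and should deliver oxygen to the adjacent trisubstituted alkene on its own face (syn, anti to the PMB ether), while the distal, only homoallylic alkene should not react.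

Step 8
Reactants: 16 (1S,2S,3R,6R)-1-(hydroxymethyl)-3-[(4-methoxybenzyl)oxy]-7-oxabicyclo[4.1.0]hept-4-en-2-ol
Product: 17 (1S,2S,3R,6R)-1-(hydroxymethyl)-7-oxabicyclo[4.1.0]hept-4-ene-2,3-diol
Conditions: DDQ, CH2Cl2/pH 7 buffer, 0 °C
Reagents that add atoms: none
Why: Oxidative PMB ether cleavage by DDQ (benzylic hydride abstraction, then hydrolysis of the oxocarbenium ion) should spare the vinyl epoxide under buffered conditions.

Step 9
Reactants: 17 (1S,2S,3R,6R)-1-(hydroxymethyl)-7-oxabicyclo[4.1.0]hept-4-ene-2,3-diol; 18 benzoyl chloride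
Product: 19 [(1S,2S,3R,6R)-3-(benzoyloxy)-2-hydroxy-7-oxabicyclo[4.1.0]hept-4-en-1-yl]methyl benzoate
Conditions: BzCl (2.1 equiv), pyridine, CH2Cl2, −40 → 0 °C
Reagents that add atoms: benzoyl chloride, O=C(Cl)c1ccccc1
Why: Kinetically controlled acylation; the primary and the allylic secondary hydroxyl should react, whereas the C2 hydroxyl, flanked by the quaternary epoxide carbon and hydrogen-bonded to the epoxide oxygen, should stay free.

Compound list
1 | ethyl (triphenylphosphoranylidene)acetate | CCOC(=O)C=P(c1ccccc1)(c1ccccc1)c1ccccc1 | starting material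
2 | N-iodosuccinimide | O=C1CCC(=O)N1I | starting material
3 | acrolein | C=CC=O | starting material
4 | ethyl iodo(triphenylphosphoranylidene)acetate | CCOC(=O)C(I)=P(c1ccccc1)(c1ccccc1)c1ccccc1 | intermediate
5 | ethyl (2Z)-2-iodopenta-2,4-dienoate | C=C/C=C(\I)C(=O)OCC | intermediate
6 | (2Z)-2-iodopenta-2,4-dien-1-ol | C=C/C=C(\I)CO | intermediate
7 | (2R)-but-3-ene-1,2-diol | C=C[C@@H](O)CO | starting material
8 | 4-methoxybenzaldehyde dimethyl acetal | COC(OC)c1ccc(OC)cc1 | starting material
9 | (4R)-4-ethenyl-2-(4-methoxyphenyl)-1,3-dioxolane (mixture at C2) | C=C[C@@H]1COC(c2ccc(OC)cc2)O1 | intermediate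
10 | (2R)-2-[(4-methoxybenzyl)oxy]but-3-en-1-ol | C=C[C@@H](OCc1ccc(OC)cc1)CO | intermediate
11 | (2R)-2-[(4-methoxybenzyl)oxy]but-3-enal | C=C[C@@H](OCc1ccc(OC)cc1)C=O | intermediate
12 | chloromagnesium (2Z)-2-(chloromagnesio)penta-2,4-dien-1-olate | C=C/C=C(\[Mg]Cl)CO[Mg]Cl | intermediate
13 | (3Z,5R,6R)-4-(hydroxymethyl)-6-[(4-methoxybenzyl)oxy]octa-1,3,7-trien-5-ol | C=C[C@@H](OCc1ccc(OC)cc1)[C@H](O)/C(CO)=C\C=C | intermediate
14 | (1R,6R)-2-(hydroxymethyl)-6-[(4-methoxybenzyl)oxy]cyclohexa-2,4-dien-1-ol | OCC1=CC=C[C@@H](OCc2ccc(OC)cc2)[C@@H]1O | intermediate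
15 | tert-butyl hydroperoxide | CC(C)(C)OO | starting material
16 | (1S,2S,3R,6R)-1-(hydroxymethyl)-3-[(4-methoxybenzyl)oxy]-7-oxabicyclo[4.1.0]hept-4-en-2-ol | OC[C@@]12O[C@@H]1C=C[C@@H](OCc3ccc(OC)cc3)[C@@H]2O | intermediate
17 | (1S,2S,3R,6R)-1-(hydroxymethyl)-7-oxabicyclo[4.1.0]hept-4-ene-2,3-diol | OC[C@@]12O[C@@H]1C=C[C@@H](O)[C@@H]2O | intermediate
18 | benzoyl chloride | O=C(Cl)c1ccccc1 | starting material
19 | [(1S,2S,3R,6R)-3-(benzoyloxy)-2-hydroxy-7-oxabicyclo[4.1.0]hept-4-en-1-yl]methyl benzoate | O=C(OC[C@@]12O[C@@H]1C=C[C@@H](OC(=O)c1ccccc1)[C@@H]2O)c1ccccc1 | target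

Total step count: 9
Longest linear sequence: 7 steps (steps 3 to 9, from 7)

Steps most likely to fail

Step 6. Chelation control may erode, giving poor facial selectivity at the new carbinol carbon. The metathesis stage may also stall in the presence of magnesium salts, or the dienol may aromatise through ruthenium hydride species. The fallback sets out from 6 and 11 and separates the two bond formations. A nickel/chromium-mediated (Nozaki–Hiyama–Kishi) coupling under a chiral sulfonamide–oxazoline chromium complex lets the reagent, not the chelate, fix the carbinol configuration. Triene diol 13 is isolated and cyclised in a separate operation with a Hoveyda–Grubbs catalyst, and the route is rejoined at 14. This fallback makes no new compound (F0).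

Step 9. The two secondary hydroxyls may not be discriminated, leading to over-acylation or 2,3-acyl migration. The fallback sets out from 16 and uses protecting groups instead of kinetic selectivity. The primary hydroxyl alone is benzoylated (BzCl, collidine, −40 °C) to give [(1S,2S,3R,6R)-2-hydroxy-3-[(4-methoxybenzyl)oxy]-7-oxabicyclo[4.1.0]hept-4-en-1-yl]methyl benzoate F1. The C2 hydroxyl is silylated (TESOTf, 2,6-lutidine) to give the C2 triethylsilyl ether of F1, F2. DDQ removes the PMB group to give the C3 alcohol F3. Benzoylation (BzCl, DMAP) gives the C2 triethylsilyl ether of the target, F4. HF·pyridine then frees the C2 hydroxyl, and the route is rejoined at 19.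

Step 5. The doubly activated α-carbon of the aldehyde may lose its configuration by enolisation, or the double bond may move into conjugation during oxidation and handling. The fallback sets out from 10 and avoids the aldehyde. Oxidation (TEMPO, PhI(OAc)2, aqueous MeCN) gives (2R)-2-[(4-methoxybenzyl)oxy]but-3-enoic acid F5. Amide formation (MeNHOMe·HCl, EDC) gives (2R)-N-methoxy-2-[(4-methoxybenzyl)oxy]-N-methylbut-3-enamide F6. Acylation of the magnesium reagent 12 (made from 6 as in step 6) gives (3Z,6R)-4-(hydroxymethyl)-6-[(4-methoxybenzyl)oxy]octa-1,3,7-trien-5-one F7. A reagent-controlled oxazaborolidine (CBS)-catalysed borane reduction should then give 13, which is closed by metathesis, and the route is rejoined at 14.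

Further compounds
F0 | step 6 | none | none
F1 | step 9 | [(1S,2S,3R,6R)-2-hydroxy-3-[(4-methoxybenzyl)oxy]-7-oxabicyclo[4.1.0]hept-4-en-1-yl]methyl benzoate | O=C(OC[C@@]12O[C@@H]1C=C[C@@H](OCc3ccc(OC)cc3)[C@@H]2O)c1ccccc1
F2 | step 9 | C2 triethylsilyl ether of F1 | O=C(OC[C@@]12O[C@@H]1C=C[C@@H](OCc3ccc(OC)cc3)[C@@H]2O[Si](CC)(CC)CC)c1ccccc1
F3 | step 9 | C3 alcohol from F2 (PMB removed) | O=C(OC[C@@]12O[C@@H]1C=C[C@@H](O)[C@@H]2O[Si](CC)(CC)CC)c1ccccc1
F4 | step 9 | C2 triethylsilyl ether of the target | O=C(OC[C@@]12O[C@@H]1C=C[C@@H](OC(=O)c1ccccc1)[C@@H]2O[Si](CC)(CC)CC)c1ccccc1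
F5 | step 5 | (2R)-2-[(4-methoxybenzyl)oxy]but-3-enoic acid | C=C[C@@H](OCc1ccc(OC)cc1)C(=O)O
F6 | step 5 | (2R)-N-methoxy-2-[(4-methoxybenzyl)oxy]-N-methylbut-3-enamide | C=C[C@@H](OCc1ccc(OC)cc1)C(=O)N(C)OC
F7 | step 5 | (3Z,6R)-4-(hydroxymethyl)-6-[(4-methoxybenzyl)oxy]octa-1,3,7-trien-5-one | C=C[C@@H](OCc1ccc(OC)cc1)C(=O)/C(CO)=C\C=C
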